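## The problem

Compound 11 is an 8-O-4' neolignan ketone in which no ring has to be built: ring A (3,4,5-trimethoxyphenyl) sits on the carbonyl carbon C7, the next carbon C8 carries the methyl group C9 and an ether oxygen, and that oxygen is bound to C4' of ring B, which has methoxy groups at C3' and C5' and an allyl group at C1'. The task is therefore to join two arenes through a C(=O)–CH(CH3)–O chain and to attach a three-carbon side chain to ring B. C8 is the only stereocenter (R), and nothing else in the molecule can induce it, so it must come from the chiral pool or from an external chiral agent. Its hydrogen lies between an aryl ketone and an aryloxy group and is easily removed, so the ketone should be made last and the stereocenter should travel as a less acidic acyl derivative. The ether oxygen is flanked by two methoxy groups, so the C8–O bond must be made with a hindered phenol oxygen. The allyl group is a terminal alkene one isomerisation away from conjugation with ring B; it will not tolerate strong base, hot metal hydride species, hydrogenation or electrophilic oxidants. The feature that opens a short route is the pattern of ring B: C1' is para to the ether oxygen and its neighbours C2' and C6' bear only hydrogen, while each of those hydrogens stands next to a methoxy group, so that in the allyl-free 2,6-dimethoxyphenyl ether C1'–H is the single unhindered C–H bond, which a sterically governed borylation can find and which electrophilic substitution, directed to C2' and C6', cannot.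

## Retrosynthesis

**C7–C1 (carbonyl to ring A).** The last bond made is the one between C7 and ring A, which divides 11 into the Weinreb amide 7 and the aryl Grignard reagent 9, prepared from the commercial bromide 8. The neighbouring cut, C8–O with a phenoxide displacing a leaving group next to the ketone, would expose an enolisable α-substituted ketone to base. The acyl substitution leaves C8 untouched and releases the ketone only when the chelated adduct 10 collapses on work-up. The precursor 7 is smaller by the whole of ring A. The forward reaction must add once, must not deprotonate C8, and must be quenched without base.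

**C1'–C7' (ring B to allyl).** The aryl–allyl bond of 7 is cut next, giving the allyl-free amide 4 and allyl bromide 5, with the aryl boronate 6 as the link. The neighbouring choice is not to cut here and to bring ring B in with its side chain already attached; that is shorter and is kept as the fallback for step 3. Three things speak for the cut. C1' cannot be reached by electrophilic substitution, so C–H borylation is the one direct way to functionalise it. Precursor 4 has a symmetric ring B that comes from the cheapest phenol, 2, and no alkene is present during the first two steps. Compounds 4 and 6 are also branching points for other C1' substituents. The forward reaction must select C1'–H, tolerate the amide, leave C8 alone and not move the double bond.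

**C(=O)–N (amide from ester).** Amide 4 is traced to the methyl ester 3 by one functional-group interchange. The amide is placed before the key step because the aminolysis uses the basic chloromagnesium amide MeN(OMe)MgCl and is better run without the alkene. The amide is also less prone than the ester to hydrolysis or enolisation in the aqueous K2CO3 of the coupling. The forward reaction must make acyl transfer faster than deprotonation at C8.

**C8–O (alkyl carbon to phenol oxygen).** Ester 3 is cut into methyl (S)-lactate 1 and 2,6-dimethoxyphenol 2. A cut on the aryl side of the oxygen would require etherifying an electron-rich, doubly ortho-substituted aryl halide with a secondary alcohol, and would need the less common lactate enantiomer. Substitution at C8 with inversion turns the natural (S)-lactate 1 into the (R) ether 3 and reduces the problem to two commodity chemicals. The forward reaction must be a clean SN2 despite the two ortho-methoxy groups.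

## Roads not taken

Alternative 1: The cut is C7–C8.
- Forward key step: an (S)-selective thiamine-diphosphate-dependent carboligase would join 3,4,5-trimethoxybenzaldehyde A2 as donor and acetaldehyde A3 as acceptor to give (S)-2-hydroxy-1-(3,4,5-trimethoxyphenyl)propan-1-one A1. A Mitsunobu inversion of A1 with 4-allyl-2,6-dimethoxyphenol A4 would then give 11.
- Merits: the skeleton bond and the stereocenter come from the achiral aldehydes A2 and A3 in one catalytic step, and the route is two steps on paper. In step count it is better than the chosen plan.
- Weak points: acceptance of A2, a donor with three methoxy groups, by an (S)-selective active site is not assured, and the enantioselectivity of such enzymes depends on the donor. The second step inverts a carbinol that is α to an aryl ketone with the hindered phenol A4. Both the activated intermediate and product 11 can enolise under the basic Mitsunobu medium, and A1 can also undergo ketol isomerisation.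
- Comparison: the chosen plan is two steps longer. Against that, its starting material is enantiopure by purchase, the inversion is done at the ester stage, and the ketone appears only in the final acidic quench.

Alternative 2: The cut is the aryl C4'–O bond with reversed polarity.
- Forward key step: 4-allyl-2,6-dimethoxyphenyllithium A5 would attack the alkyl-bearing oxygen of the tetrahydropyranyl monoperoxyacetal of (R)-1-(tert-butyldimethylsilyloxy)propane-2-hydroperoxide A6, the acetal oxygen leaving as its lithium alkoxide. The product is (R)-tert-butyl[2-(4-allyl-2,6-dimethoxyphenoxy)propoxy]dimethylsilane A7.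
- Merits: the ether forms with retention because no bond to C8 is touched, and the hindered oxygen never has to act as a nucleophile. On that one point it is better than a Mitsunobu reaction.
- Weak points: A7 is at the wrong oxidation level. Desilylation, oxidation to (R)-2-(4-allyl-2,6-dimethoxyphenoxy)propanal A8, aryl addition and re-oxidation are still needed, and A8 is the most epimerisable compound of the series. A6 takes several steps to make and is a peroxide. Generating A5 must compete with deprotonation of the doubly activated allylic and benzylic CH2 group.
- Comparison: the sequence is at least twice as long as the chosen one, and the lactate Mitsunobu of the chosen plan already solves the problem that the umpolung addresses.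

Alternative 3: The cut is C8–C9.
- Forward key step: the sodium Z-enolate of (S)-4-benzyl-3-[2-(4-allyl-2,6-dimethoxyphenoxy)acetyl]oxazolidin-2-one A9 would be methylated on the face away from the benzyl group to give (S)-4-benzyl-3-[(R)-2-(4-allyl-2,6-dimethoxyphenoxy)propanoyl]oxazolidin-2-one A10. Exchange of the auxiliary of A10 for the N-methoxy-N-methylamide would join the chosen route at 7.
- Merits: facial control is dependable, A10 can be separated from its C8 epimer so the stereochemical purity can be upgraded, and either enantiomer is available. It does not rely on the fidelity of an SN2 inversion, and in that respect it is the safer road.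
- Weak points: four steps from A4 are needed to reach 7 (O-alkylation, attachment of the auxiliary to give A9, methylation to A10, transamination). The auxiliary is stoichiometric, the methyl electrophile is the smallest and least selective, and the enolate of an aryloxyacetyl imide such as A9 can fragment to a ketene.
- Comparison: the chosen plan reaches 7 in three steps and takes the stereocenter ready-made from lactate.

Key step: step 3

## Route

Step 1
Reactants: 1 methyl (S)-lactate; 2 2,6-dimethoxyphenol
Product: 3 methyl (R)-2-(2,6-dimethoxyphenoxy)propanoate
Conditions: PPh3, DIAD, THF, 0 °C to rt
Reagents that add atoms: none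
Why: Mitsunobu etherification; the phenol is acidic enough to protonate the betaine, and the phenoxide displaces the oxyphosphonium group at C8 by SN2 with inversion, so the (S) alcohol gives the (R) aryl ether. The adjacent ester accelerates the substitution and the small secondary centre offsets the two ortho-methoxy groups.

Step 2
Reactants: 3 methyl (R)-2-(2,6-dimethoxyphenoxy)propanoate
Product: 4 (R)-2-(2,6-dimethoxyphenoxy)-N-methoxy-N-methylpropanamide
Conditions: MeNH(OMe)·HCl, i-PrMgCl, THF, −20 °C
Reagents that add atoms: N,O-dimethylhydroxylamine hydrochloride, CNOC.Cl
Why: Direct aminolysis of an ester by the chloromagnesium amide of N,O-dimethylhydroxylamine (Weinreb amide synthesis); adding i-PrMgCl to a mixture of ester and amine salt forms the amide nucleophile before the Grignard reagent can attack the ester. At −20 °C acyl transfer should outrun deprotonation at C8, so the configuration is kept.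

Step 3
Reactants: 4 (R)-2-(2,6-dimethoxyphenoxy)-N-methoxy-N-methylpropanamide; 5 allyl bromide
Product: 7 (R)-2-(4-allyl-2,6-dimethoxyphenoxy)-N-methoxy-N-methylpropanamide, via aryl pinacol boronate 6 (not isolated)
Conditions: [Ir(OMe)(cod)]2 (cat.), 4,4'-di-tert-butyl-2,2'-bipyridine (cat.), B2pin2 (1.0 equiv), THF, 80 °C (sealed); volatiles removed; then Pd(PPh3)4 (cat.), allyl bromide, K2CO3, THF/H2O, 60 °C
Reagents that add atoms: none
Why: This is an iridium-catalysed aromatic C–H borylation followed in the same flask by a Suzuki–Miyaura coupling with an allylic halide, a sequence known for 1,2,3-trisubstituted benzenes, which are borylated at C5. [Ir(OMe)(cod)]2, the bipyridine and B2pin2 form the trivalent iridium tris(boryl) complex, which cleaves an arene C–H bond by oxidative addition to a pentavalent iridium aryl hydride and releases boronate 6 by C–B reductive elimination. The step needs regioselectivity and ring B supplies it: C1'–H is the only C–H whose two neighbours carry hydrogen, whereas C2'–H and C6'–H each lie next to a methoxy group that the crowded tris(boryl) centre cannot pass. The N-methyl, O-methyl and C8–H bonds are sp3 C–H bonds that this bipyridine catalyst does not attack at a competitive rate. After removal of the volatiles, pinacolborane included, zerovalent palladium from Pd(PPh3)4 ionises allyl bromide to an η3-allyl complex of divalent palladium, carbonate-assisted transmetalation moves the aryl group from boron to palladium, and reductive elimination forms the C1'–C7' bond; the allyl fragment is symmetric, so no linear or branched question arises. No ring closes and no stereocenter is created; C8 is α to an amide, not a ketone, so aqueous K2CO3 at 60 °C should leave it untouched. The moderate temperature and short exposure to palladium are chosen to keep the terminal alkene from migrating into conjugation with ring B.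

Step 4
Reactants: 7 (R)-2-(4-allyl-2,6-dimethoxyphenoxy)-N-methoxy-N-methylpropanamide; 8 5-bromo-1,2,3-trimethoxybenzene
Product: 11 (R)-2-(4-allyl-2,6-dimethoxyphenoxy)-1-(3,4,5-trimethoxyphenyl)propan-1-one, via 3,4,5-trimethoxyphenylmagnesium bromide 9 (not isolated), via bromomagnesium tetrahedral adduct 10 (not isolated)
Conditions: 8, Mg, I2 (cat.), THF, 40 °C; then 7, THF, −20 to 0 °C; cold 1 M HCl
Reagents that add atoms: none
Why: Weinreb ketone synthesis; the aryl Grignard reagent adds once to the amide to give the five-membered magnesium chelate 10, which cannot enolise or accept a second aryl group and releases the ketone only in the acidic quench. The aryl Grignard reagent is a poor kinetic base at this temperature and the ketone never meets base, so the (R) configuration at C8 should be carried into 11.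

## Compound list

1 | methyl (S)-lactate (methyl (2S)-2-hydroxypropanoate) | C[C@H](O)C(=O)OC | starting material
2 | 2,6-dimethoxyphenol | COc1cccc(OC)c1O | starting material
3 | methyl (R)-2-(2,6-dimethoxyphenoxy)propanoate | COc1cccc(OC)c1O[C@H](C)C(=O)OC | intermediate
4 | (R)-2-(2,6-dimethoxyphenoxy)-N-methoxy-N-methylpropanamide | COc1cccc(OC)c1O[C@H](C)C(=O)N(C)OC | intermediate
5 | allyl bromide | C=CCBr | starting material
6 | (R)-2-[2,6-dimethoxy-4-(4,4,5,5-tetramethyl-1,3,2-dioxaborolan-2-yl)phenoxy]-N-methoxy-N-methylpropanamide | COc1cc(B2OC(C)(C)C(C)(C)O2)cc(OC)c1O[C@H](C)C(=O)N(C)OC | intermediate (not isolated)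
7 | (R)-2-(4-allyl-2,6-dimethoxyphenoxy)-N-methoxy-N-methylpropanamide | C=CCc1cc(OC)c(O[C@H](C)C(=O)N(C)OC)c(OC)c1 | intermediate
8 | 5-bromo-1,2,3-trimethoxybenzene | COc1cc(Br)cc(OC)c1OC | starting material
9 | 3,4,5-trimethoxyphenylmagnesium bromide | COc1cc([Mg]Br)cc(OC)c1OC | intermediate (not isolated)
10 | bromomagnesium (2R)-2-(4-allyl-2,6-dimethoxyphenoxy)-1-[methoxy(methyl)amino]-1-(3,4,5-trimethoxyphenyl)propan-1-olate, either configuration at C1, which is lost on work-up | C=CCc1cc(OC)c(O[C@H](C)C(O[Mg]Br)(N(C)OC)c2cc(OC)c(OC)c(OC)c2)c(OC)c1 | intermediate (not isolated)
11 | (R)-2-(4-allyl-2,6-dimethoxyphenoxy)-1-(3,4,5-trimethoxyphenyl)propan-1-one | C=CCc1cc(OC)c(O[C@H](C)C(=O)c2cc(OC)c(OC)c(OC)c2)c(OC)c1 | target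

## Step count and risks

Total steps: 4. Longest linear sequence: 4 steps (1 → 3 → 4 → 7 → 11).

**Step 3 (key step).** Three things are most likely to go wrong.
- The borylation may stall because the chelating N-methoxy amide holds the iridium centre.
- In the coupling stage, residual boron reagents may consume allyl bromide, the electron-rich boronate may protodeboronate in warm aqueous base, or a palladium hydride such as HPdBr(PPh3)2 may shift the double bond into conjugation.
- Slow erosion at C8 is the least likely problem.

If these cannot be cured by isolating 6 before the coupling, the fallback gives up the C–H functionalisation and brings ring B in with its side chain. It sets out from 1: Mitsunobu reaction with commercial 4-allyl-2,6-dimethoxyphenol F1 (PPh3, DIAD, THF) should give methyl (R)-2-(4-allyl-2,6-dimethoxyphenoxy)propanoate F2. Aminolysis of F2 as in step 2 returns to the route at 7. This fallback is one step shorter than the main line, at the price of a dearer phenol and of losing 4 and 6 as branching points.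

**Step 4.** The likely failure is loss of configuration at C8, either by deprotonation of the amide if the addition is sluggish and has to be warmed, or by enolisation of the ketone during work-up and chromatography. The fallback sets out from 7 and does the carbon–carbon bond formation at −78 °C. Reduction with i-Bu2AlH (THF, −78 °C) gives (R)-2-(4-allyl-2,6-dimethoxyphenoxy)propanal F3, which is used at once. Addition of 9 at −78 °C gives (2R)-2-(4-allyl-2,6-dimethoxyphenoxy)-1-(3,4,5-trimethoxyphenyl)propan-1-ol F4 as a mixture of C7 epimers. Both epimers converge on oxidation with Dess–Martin periodinane in CH2Cl2, returning to the route at 11.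

**Step 2.** The risk is partial epimerisation at C8 by the basic chloromagnesium amide or by excess i-PrMgCl, and competing addition of i-PrMgCl to the ester. The fallback sets out from 3: saponification with LiOH in THF/H2O at 0 °C gives (R)-2-(2,6-dimethoxyphenoxy)propanoic acid F5. Coupling of F5 with N,O-dimethylhydroxylamine hydrochloride (EDC·HCl, HOBt, N-methylmorpholine, CH2Cl2) returns to the route at 4.

**Step 1.** The hindered phenol may be alkylated slowly, so that elimination of the activated lactate or alkylation of the hydrazide competes, and removal of the phosphine oxide may be tedious. The fallback sets out from 1 and replaces redox activation by a sulfonate displacement. Tosylation (TsCl, Et3N, DMAP cat., CH2Cl2) gives methyl (S)-2-(tosyloxy)propanoate F6. Displacement by the phenoxide of 2 (K2CO3, MeCN, 60 °C) with inversion returns to the route at 3.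

## Further compounds

F1 | step 3 | 4-allyl-2,6-dimethoxyphenol | C=CCc1cc(OC)c(O)c(OC)c1
F2 | step 3 | methyl (R)-2-(4-allyl-2,6-dimethoxyphenoxy)propanoate | C=CCc1cc(OC)c(O[C@H](C)C(=O)OC)c(OC)c1
F3 | step 4 | (R)-2-(4-allyl-2,6-dimethoxyphenoxy)propanal | C=CCc1cc(OC)c(O[C@H](C)C=O)c(OC)c1
F4 | step 4 | (2R)-2-(4-allyl-2,6-dimethoxyphenoxy)-1-(3,4,5-trimethoxyphenyl)propan-1-ol, both C1 epimers | C=CCc1cc(OC)c(O[C@H](C)C(O)c2cc(OC)c(OC)c(OC)c2)c(OC)c1
F5 | step 2 | (R)-2-(2,6-dimethoxyphenoxy)propanoic acid | COc1cccc(OC)c1O[C@H](C)C(=O)O
F6 | step 1 | methyl (S)-2-(tosyloxy)propanoate | C[C@H](OS(=O)(=O)c1ccc(C)cc1)C(=O)OC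
A1 | alternative 1 | (S)-2-hydroxy-1-(3,4,5-trimethoxyphenyl)propan-1-one | O[C@@H](C)C(=O)c1cc(OC)c(OC)c(OC)c1
A2 | alternative 1 | 3,4,5-trimethoxybenzaldehyde | COc1cc(C=O)cc(OC)c1OC
A3 | alternative 1 | acetaldehyde | CC=O
A4 | alternative 1 | 4-allyl-2,6-dimethoxyphenol | C=CCc1cc(OC)c(O)c(OC)c1
A5 | alternative 2 | 4-allyl-2,6-dimethoxyphenyllithium | [Li]c1c(OC)cc(CC=C)cc1OC
A6 | alternative 2 | 2-{[(2R)-1-(tert-butyldimethylsilyloxy)propan-2-yl]peroxy}tetrahydro-2H-pyran, mixture at the acetal carbon | C[C@H](CO[Si](C)(C)C(C)(C)C)OOC1CCCCO1
A7 | alternative 2 | (R)-tert-butyl[2-(4-allyl-2,6-dimethoxyphenoxy)propoxy]dimethylsilane | C=CCc1cc(OC)c(O[C@H](C)CO[Si](C)(C)C(C)(C)C)c(OC)c1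
A8 | alternative 2 | (R)-2-(4-allyl-2,6-dimethoxyphenoxy)propanal | C=CCc1cc(OC)c(O[C@H](C)C=O)c(OC)c1
A9 | alternative 3 | (S)-4-benzyl-3-[2-(4-allyl-2,6-dimethoxyphenoxy)acetyl]oxazolidin-2-one | C=CCc1cc(OC)c(OCC(=O)N2[C@@H](Cc3ccccc3)COC2=O)c(OC)c1
A10 | alternative 3 | (S)-4-benzyl-3-[(R)-2-(4-allyl-2,6-dimethoxyphenoxy)propanoyl]oxazolidin-2-one | C=CCc1cc(OC)c(O[C@H](C)C(=O)N2[C@@H](Cc3ccccc3)COC2=O)c(OC)c1
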